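**Plan**

- Retrosynthetic cuts: C16=C17 (α-methylenation); C13–C16 (carbenoid C–H insertion, ring D); C15–C16 (diazoketone from the C15 acid); the C7 acyl group moved from O20 back to O11 (bridged γ-lactone); C8–C14 and C8–C15 (enolate alkylation and acylation); C9–C10 together with C5–C6 (one radical cascade).
- This leaves two fragments: a ring A homoallylic oxalate (C1–C5, C10, C18–C20) and (R)-5-(3-chloropropyl)butenolide (C7–C9, C11–C14).
- Forward: the γ-lactone on ring A and the C9–C10 bond form in one photoredox cascade; ring C closes by bridging alkylation of the butyrolactone; the C7 acyl group is moved to O20 (δ-lactone); ring D closes by transannular C–H insertion; methylenation ends the route.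
- Stereochemistry: C4 from a Cu-catalysed asymmetric conjugate addition; C11 from a Zn–ProPhenol alkynylation; C5 and C10 are relayed from C4 in the cascade; C9 is set anti to the C11 side chain on the butenolide; C8 is fixed by the bridged lactone; C13 by insertion with retention.

Key step: step 18

Remark: ent-kaurane numbering (C1–C20) is used for all intermediates; in steps 3 and 9 the ligand enantiomer is the one that gives the configuration shown.

**Route**

Step 1
Reactants: 1 3-methoxybenzyl alcohol
Product: 3 3-(hydroxymethyl)cyclohex-2-en-1-one, via (5-methoxycyclohexa-1,4-dien-1-yl)methanol 2 (not isolated)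
Conditions: Li, NH3(l), THF, t-BuOH, −78 to −33 °C; then 2 M HCl, THF, rt
Reagents that add atoms: water, O
Why: Birch reduction of the anisole (as its lithium benzyloxide, which resists benzylic C–O cleavage) should give the 2,5-dihydro enol ether, and acid hydrolysis with migration of the β,γ-alkene into conjugation should give the enone.

Step 2
Reactants: 3 3-(hydroxymethyl)cyclohex-2-en-1-one
Product: 4 3-{[(tert-butyldimethylsilyl)oxy]methyl}cyclohex-2-en-1-one
Conditions: TBSCl, imidazole, CH2Cl2, 0 °C to rt
Reagents that add atoms: tert-butyldimethylsilyl chloride, CC(C)(C)[Si](C)(C)Cl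
Why: Imidazole-mediated silylation of a primary alcohol is routine and protects the future C19 oxygen through the organometallic steps.

Step 3
Reactants: 4 3-{[(tert-butyldimethylsilyl)oxy]methyl}cyclohex-2-en-1-one
Product: 6 (R)-3-{[(tert-butyldimethylsilyl)oxy]methyl}-3-methylcyclohex-1-en-1-yl trifluoromethanesulfonate, via bromomagnesium (R)-3-{[(tert-butyldimethylsilyl)oxy]methyl}-3-methylcyclohex-1-en-1-olate 5 (not isolated)
Conditions: MeMgBr, Cu(OTf)2 (3 mol%), chiral imidazolinium salt (NHC precursor, 4 mol%), Et2O, 0 °C; then N-(5-chloro-2-pyridyl)bis(trifluoromethanesulfonimide), THF, −78 °C to rt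
Reagents that add atoms: methylmagnesium bromide, C[Mg]Br; N-(5-chloro-2-pyridyl)bis(trifluoromethanesulfonimide), O=S(=O)(N(c1ccc(Cl)cn1)S(=O)(=O)C(F)(F)F)C(F)(F)F
Why: Copper–NHC-catalysed asymmetric conjugate addition of a methyl Grignard reagent to a β-substituted cyclohexenone sets the C4 quaternary centre by ligand-controlled face selection, and O-triflation of the regiodefined magnesium enolate places the enol triflate on the C5 side only.

Step 4
Reactants: 6 (R)-3-{[(tert-butyldimethylsilyl)oxy]methyl}-3-methylcyclohex-1-en-1-yl trifluoromethanesulfonate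
Product: 7 [(R)-3-{[(tert-butyldimethylsilyl)oxy]methyl}-3-methylcyclohex-1-en-1-yl]methanol
Conditions: Bu3SnCH2OH, Pd(PPh3)4 (5 mol%), LiCl, 1,4-dioxane, 100 °C
Reagents that add atoms: (tributylstannyl)methanol, CCCC[Sn](CCCC)(CCCC)CO
Why: Stille coupling of an enol triflate with (tributylstannyl)methanol transfers the hydroxymethyl group selectively and installs C20 on C10 at the alcohol oxidation level.

Step 5
Reactants: 7 [(R)-3-{[(tert-butyldimethylsilyl)oxy]methyl}-3-methylcyclohex-1-en-1-yl]methanol
Product: 8 {[(R)-3-[(benzyloxy)methyl]-1-methylcyclohex-2-en-1-yl]methoxy}(tert-butyl)dimethylsilane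
Conditions: NaH, BnBr, Bu4NI (cat.), THF, 0 °C to rt
Reagents that add atoms: benzyl bromide, BrCc1ccccc1
Why: Williamson etherification of the primary allylic alkoxide gives a C20 benzyl ether that is inert to the radical, enolate and carbonate steps and is removed later by hydrogenolysis.

Step 6
Reactants: 8 {[(R)-3-[(benzyloxy)methyl]-1-methylcyclohex-2-en-1-yl]methoxy}(tert-butyl)dimethylsilane
Product: 9 [(R)-3-[(benzyloxy)methyl]-1-methylcyclohex-2-en-1-yl]methanol
Conditions: Bu4NF, THF, rt
Reagents that add atoms: none
Why: Fluoride desilylation frees the neopentyl C19 alcohol without touching the benzyl ether or the alkene.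

Step 7
Reactants: 9 [(R)-3-[(benzyloxy)methyl]-1-methylcyclohex-2-en-1-yl]methanol
Product: 12 cesium 2-{[(R)-3-[(benzyloxy)methyl]-1-methylcyclohex-2-en-1-yl]methoxy}-2-oxoacetate, via [(R)-3-[(benzyloxy)methyl]-1-methylcyclohex-2-en-1-yl]methyl 2-chloro-2-oxoacetate 10 (not isolated), via 2-{[(R)-3-[(benzyloxy)methyl]-1-methylcyclohex-2-en-1-yl]methoxy}-2-oxoacetic acid 11 (not isolated)
Conditions: (COCl)2, Et2O, 0 °C to rt; evaporate; H2O, THF; then CsOH (1.0 equiv)
Reagents that add atoms: oxalyl chloride, ClC(=O)C(=O)Cl; water, O; cesium hydroxide, [Cs+].[OH-]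
Why: O-acylation with excess oxalyl chloride, hydrolysis of the remaining acid chloride and neutralisation give the cesium half-oxalate, the standard photoredox precursor of an alkoxycarbonyl radical.

Step 8
Reactants: 13 4-chloro-1,1-dimethoxybutane
Product: 14 4-chlorobutanal
Conditions: 1 M HCl, acetone, rt; used at once
Reagents that add atoms: water, O
Why: Acid-catalysed acetal hydrolysis releases the labile aldehyde immediately before use.

Step 9
Reactants: 14 4-chlorobutanal; 15 methyl propiolate
Product: 16 methyl (R)-7-chloro-4-hydroxyhept-2-ynoate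
Conditions: Me2Zn, ProPhenol (10 mol%), Ph3PO (20 mol%), toluene, 4 °C
Reagents that add atoms: none
Why: Zinc–ProPhenol-catalysed asymmetric alkynylation adds the zinc propiolate to the Si face of the aldehyde and sets C11 as R; the weakly nucleophilic zinc alkoxide should not displace the δ-chloride.

Step 10
Reactants: 16 methyl (R)-7-chloro-4-hydroxyhept-2-ynoate
Product: 18 (R)-5-(3-chloropropyl)furan-2(5H)-one, via methyl (R,Z)-7-chloro-4-hydroxyhept-2-enoate 17 (not isolated)
Conditions: H2 (1 atm), Lindlar catalyst, quinoline, EtOAc, rt; then PPTS (cat.), CH2Cl2, rt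
Reagents that add atoms: none
Why: Lindlar semihydrogenation gives the Z-enoate, which lactonises to the butenolide without touching the C11 stereocentre or the alkyl chloride.

Step 11
Reactants: 12 cesium 2-{[(R)-3-[(benzyloxy)methyl]-1-methylcyclohex-2-en-1-yl]methoxy}-2-oxoacetate; 18 (R)-5-(3-chloropropyl)furan-2(5H)-one
Product: 19 (4R,5R,9R,10R,11R)-bis-lactone: (3aR,7R,7aR)-7-[(benzyloxy)methyl]-7-[(2R,3R)-2-(3-chloropropyl)-5-oxooxolan-3-yl]-3a-methylhexahydro-2-benzofuran-1(3H)-one
Conditions: [Ir{dF(CF3)ppy}2(dtbbpy)]PF6 (2 mol%), 18 (1.5 equiv), H2O (10 equiv), DME/DMF 3:1, blue LEDs, 40 °C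
Reagents that add atoms: none
Why: Photoredox oxidation of the oxalate with loss of CO2 gives an alkoxycarbonyl radical that closes the ring A γ-lactone by 5-exo-trig attack on C5 (cis fusion is forced, which sets C5), and the resulting tertiary C10 radical should undergo Giese addition to the butenolide β-carbon anti to the C5–C6 bond (convex face, sets C10) and anti to the 3-chloropropyl group (sets C9) before reduction and protonation at C8.

Step 12
Reactants: 19 the bis-lactone
Product: 20 tert-butyl (4R,5R)-5-(3-chloropropyl)-4-[(3aR,7R,7aR)-7-[(benzyloxy)methyl]-3a-methyl-1-oxooctahydro-2-benzofuran-7-yl]-2-oxooxolane-3-carboxylate (C8 epimers)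
Conditions: LiHMDS (2.2 equiv), THF, −78 °C; Boc2O, −78 to −40 °C
Reagents that add atoms: di-tert-butyl dicarbonate, CC(C)(C)OC(=O)OC(=O)OC(C)(C)C
Why: Claisen-type C-acylation of the kinetic butyrolactone enolate (C8–H2 is the only accessible α-position, since C5–H lies between two quaternary carbons) installs C15 as a tert-butyl ester, and at −78 °C the primary chloride should not be alkylated.

Step 13
Reactants: 20 the tert-butyl 2-oxooxolane-3-carboxylate
Product: 22 tert-butyl (4R,5R,8R,9S,10R,11R)-bridged lactone: 6-oxabicyclo[3.2.1]octan-7-one (C7 lactone to O11) with the tert-butyl ester on C8 and the ring A lactone unit on C9, via the corresponding 3-iodopropyl lactone 21 (not isolated)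
Conditions: NaI, Cs2CO3, DMF, 60 °C
Reagents that add atoms: none
Why: Finkelstein exchange and intramolecular C-alkylation of the lactone–ester enolate (6-exo-tet) close ring C; the tether from C11 can only reach the enolate face on its own side, so the C8 quaternary centre forms with C14 cis to C12 and with the lactone carbonyl (C7) cis, and the ester (C15) trans, to C10.

Step 14
Reactants: 22 the bridged lactone benzyl ether
Product: 24 tert-butyl 11-hydroxy 7,20-δ-lactone 6,19-γ-lactone (ring D absent; configuration unchanged), via the C20 alcohol of the bridged lactone 23 (not isolated)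
Conditions: H2 (1 atm), Pd/C, EtOAc, rt; filter; DBU (0.2 equiv), toluene, 40 °C
Reagents that add atoms: none
Why: Hydrogenolysis frees the C20 alcohol, and base-catalysed translactonisation should move the C7 acyl group from O11 to the primary O20, trading the strained bridged γ-lactone for a fused δ-lactone; the tert-butyl ester is inert, so only the carboxyl cis to C10 lactonises and the cis fusion is secured.

Step 15
Reactants: 24 the 11-hydroxy bis-lactone tert-butyl ester
Product: 25 the 11-chloroacetate of 24
Conditions: (ClCH2CO)2O, pyridine, DMAP (cat.), CH2Cl2, 0 °C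
Reagents that add atoms: chloroacetic anhydride, ClCC(=O)OC(=O)CCl
Why: Acylation caps O11 against O–H insertion and return to the bridged lactone; the chloroacetate deactivates the C11–H bond more strongly than an acetate and can later be removed by thiourea without alkoxide base.

Step 16
Reactants: 25 the 11-chloroacetate tert-butyl ester
Product: 26 C15 carboxylic acid (8-carboxy 7,20:6,19-bis-lactone 11-chloroacetate)
Conditions: TFA/CH2Cl2 1:4, 0 °C to rt
Reagents that add atoms: none
Why: Acidolysis of the tert-butyl ester via the tert-butyl cation spares both lactones and the chloroacetate, and the fully substituted malonic half-acid should not decarboxylate at room temperature.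

Step 17
Reactants: 26 the C15 carboxylic acid
Product: 28 C8 diazoacetyl bis-lactone 11-chloroacetate (ring D absent), via the C15 acid chloride 27 (not isolated)
Conditions: (COCl)2, DMF (cat.), CH2Cl2, 0 °C to rt; evaporate; TMSCHN2, THF/MeCN 1:1, 0 °C to rt
Reagents that add atoms: (trimethylsilyl)diazomethane, C[Si](C)(C)C=[N+]=[N-]
Why: C-acylation of (trimethylsilyl)diazomethane by the acid chloride and loss of the silyl group to chloride is the first half of an Arndt–Eistert sequence; the acid chloride has no α-hydrogen, so no ketene can form.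

Step 18
Reactants: 28 the C8 diazoacetyl bis-lactone 11-chloroacetate
Product: 29 16-desmethylene ludongnin A 11-chloroacetate
Conditions: Rh2(OAc)4 (2 mol%), CH2Cl2, 40 °C, slow addition of 28
Reagents that add atoms: none
Why: Rh2(OAc)4 decomposes the diazoketone with loss of N2 to an electrophilic rhodium carbenoid at C16, which inserts into a C–H bond through a concerted three-centre transition state with retention at carbon. The closest known reaction type is the Rh(II)-catalysed intramolecular 1,5 C–H insertion of α-diazoketones to cyclopentanones, including transannular closures of axial diazoacetyl cyclohexanes to bicyclo[3.2.1]octanones. Ring D closes as a five-membered ring (1,5-insertion) that bridges C8 and C13 of ring C 1,3-diaxially. The new C13 stereocentre is dictated by C8: only the C13–H syn-axial to the C8 acyl group can be reached, and insertion with retention makes the two-carbon bridge cis. The step needs site selectivity for the secondary C13–H over the other syn-axial hydrogen at C11 and over more remote C–H bonds; the 1,5-geometry disfavours the remote ones, C8 and C10 carry no hydrogen, and the chloroacetoxy group inductively deactivates C11–H. The reactive chair with axial C8 acyl and axial C10 (the ring C conformation of the target) should be reached by ring inversion before the carbenoid is consumed (Curtin–Hammett).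

Step 19
Reactants: 29 16-desmethylene ludongnin A 11-chloroacetate
Product: 30 16-desmethylene ludongnin A (11-hydroxy-15-oxo-17-nor bis-lactone)
Conditions: thiourea, NaHCO3, EtOH/THF, 55 °C
Reagents that add atoms: none
Why: S-alkylation of thiourea by the chloroacetate and cyclisation to the aminothiazolone releases the C11 alcohol under near-neutral conditions, avoiding alkoxide-induced retro-Claisen cleavage of the non-enolisable β-keto lactone; with ring D in place the equatorial 11-OH cannot reach C7.

Step 20
Reactants: 30 16-desmethylene ludongnin A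
Product: 31 ludongnin A
Conditions: (CH2O)n, PhNHMe·CF3CO2H, THF, reflux
Reagents that add atoms: formaldehyde (from paraformaldehyde), C=O
Why: Mannich-type α-methylenation through the N-methylanilinium iminium ion and β-elimination of the amine acts at C16, the only enolisable position next to the C15 ketone, under mildly acidic conditions that the lactones and the free alcohol tolerate.

**Compound list**

1 | 3-methoxybenzyl alcohol | COc1cccc(CO)c1 | starting material
2 | (5-methoxycyclohexa-1,4-dien-1-yl)methanol | COC1=CCC=C(CO)C1 | intermediate (not isolated)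
3 | 3-(hydroxymethyl)cyclohex-2-en-1-one | O=C1CCCC(CO)=C1 | intermediate
4 | 3-{[(tert-butyldimethylsilyl)oxy]methyl}cyclohex-2-en-1-one | CC(C)(C)[Si](C)(C)OCC1=CC(=O)CCC1 | intermediate
5 | bromomagnesium (R)-3-{[(tert-butyldimethylsilyl)oxy]methyl}-3-methylcyclohex-1-en-1-olate | CC(C)(C)[Si](C)(C)OC[C@]1(C)CCCC(O[Mg]Br)=C1 | intermediate (not isolated)
6 | (R)-3-{[(tert-butyldimethylsilyl)oxy]methyl}-3-methylcyclohex-1-en-1-yl trifluoromethanesulfonate | CC(C)(C)[Si](C)(C)OC[C@]1(C)CCCC(OS(=O)(=O)C(F)(F)F)=C1 | intermediate
7 | [(R)-3-{[(tert-butyldimethylsilyl)oxy]methyl}-3-methylcyclohex-1-en-1-yl]methanol | CC(C)(C)[Si](C)(C)OC[C@]1(C)CCCC(CO)=C1 | intermediate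
8 | {[(R)-3-[(benzyloxy)methyl]-1-methylcyclohex-2-en-1-yl]methoxy}(tert-butyl)dimethylsilane | CC(C)(C)[Si](C)(C)OC[C@]1(C)CCCC(COCc2ccccc2)=C1 | intermediate
9 | [(R)-3-[(benzyloxy)methyl]-1-methylcyclohex-2-en-1-yl]methanol | OC[C@]1(C)CCCC(COCc2ccccc2)=C1 | intermediate
10 | [(R)-3-[(benzyloxy)methyl]-1-methylcyclohex-2-en-1-yl]methyl 2-chloro-2-oxoacetate | ClC(=O)C(=O)OC[C@]1(C)CCCC(COCc2ccccc2)=C1 | intermediate (not isolated)
11 | 2-{[(R)-3-[(benzyloxy)methyl]-1-methylcyclohex-2-en-1-yl]methoxy}-2-oxoacetic acid | OC(=O)C(=O)OC[C@]1(C)CCCC(COCc2ccccc2)=C1 | intermediate (not isolated)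
12 | cesium 2-{[(R)-3-[(benzyloxy)methyl]-1-methylcyclohex-2-en-1-yl]methoxy}-2-oxoacetate | [Cs+].[O-]C(=O)C(=O)OC[C@]1(C)CCCC(COCc2ccccc2)=C1 | intermediate
13 | 4-chloro-1,1-dimethoxybutane (4-chlorobutanal dimethyl acetal) | COC(CCCCl)OC | starting material
14 | 4-chlorobutanal | O=CCCCCl | intermediate
15 | methyl propiolate | C#CC(=O)OC | starting material
16 | methyl (R)-7-chloro-4-hydroxyhept-2-ynoate | ClCCC[C@@H](O)C#CC(=O)OC | intermediate
17 | methyl (R,Z)-7-chloro-4-hydroxyhept-2-enoate | ClCCC[C@@H](O)/C=C\C(=O)OC | intermediate (not isolated)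
18 | (R)-5-(3-chloropropyl)furan-2(5H)-one | ClCCC[C@H]1OC(=O)C=C1 | intermediate
19 | (3aR,7R,7aR)-7-[(benzyloxy)methyl]-7-[(2R,3R)-2-(3-chloropropyl)-5-oxooxolan-3-yl]-3a-methylhexahydro-2-benzofuran-1(3H)-one | ClCCC[C@H]1OC(=O)C[C@@H]1[C@@]1(CCC[C@@]2(C)COC(=O)[C@H]21)COCc1ccccc1 | intermediate
20 | tert-butyl 2-oxooxolane-3-carboxylate derived from 19 (C15 ester on C8; C8 epimers, other centres as in 19) | ClCCC[C@H]1OC(=O)C(C(=O)OC(C)(C)C)[C@@H]1[C@@]1(CCC[C@@]2(C)COC(=O)[C@H]21)COCc1ccccc1 | intermediate
21 | 3-iodopropyl analogue of 20 (C8 epimers) | ICCC[C@H]1OC(=O)C(C(=O)OC(C)(C)C)[C@@H]1[C@@]1(CCC[C@@]2(C)COC(=O)[C@H]21)COCc1ccccc1 | intermediate (not isolated)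
22 | (4R,5R,8R,9S,10R,11R)-bridged lactone: tert-butyl 7-oxo-6-oxabicyclo[3.2.1]octane-1-carboxylate (C7 lactone to O11, ester = C15 on C8) bearing at C9 the (3aR,7R,7aR)-7-[(benzyloxy)methyl]-3a-methyl-1-oxooctahydro-2-benzofuran-7-yl group | CC(C)(C)OC(=O)[C@]12CCC[C@@H](OC2=O)[C@H]1[C@@]1(CCC[C@@]2(C)COC(=O)[C@H]21)COCc1ccccc1 | intermediate
23 | C20 alcohol of 22 (benzyl removed, bridged lactone intact) | CC(C)(C)OC(=O)[C@]12CCC[C@@H](OC2=O)[C@H]1[C@@]1(CCC[C@@]2(C)COC(=O)[C@H]21)CO | intermediate (not isolated)
24 | tert-butyl 11-hydroxy-6,7-seco-ent-kaurane-type 6,19:7,20-diolide-15-oate lacking C16/C17 (ring D open; C11 free alcohol; centres as in 31) | CC(C)(C)OC(=O)[C@]12CCC[C@@H](O)[C@H]1[C@@]1(CCC[C@@]3(C)COC(=O)[C@H]31)COC2=O | intermediate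
25 | 11-chloroacetate of 24 | CC(C)(C)OC(=O)[C@]12CCC[C@@H](OC(=O)CCl)[C@H]1[C@@]1(CCC[C@@]3(C)COC(=O)[C@H]31)COC2=O | intermediate
26 | C15 carboxylic acid from 25 (8-carboxy bis-lactone 11-chloroacetate) | OC(=O)[C@]12CCC[C@@H](OC(=O)CCl)[C@H]1[C@@]1(CCC[C@@]3(C)COC(=O)[C@H]31)COC2=O | intermediate
27 | C15 acid chloride of 26 | ClC(=O)[C@]12CCC[C@@H](OC(=O)CCl)[C@H]1[C@@]1(CCC[C@@]3(C)COC(=O)[C@H]31)COC2=O | intermediate (not isolated)
28 | C8 diazoacetyl bis-lactone 11-chloroacetate lacking ring D | [N-]=[N+]=CC(=O)[C@]12CCC[C@@H](OC(=O)CCl)[C@H]1[C@@]1(CCC[C@@]3(C)COC(=O)[C@H]31)COC2=O | intermediate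
29 | 16-desmethylene ludongnin A 11-chloroacetate | C1C(=O)[C@]23C[C@H]1C[C@@H](OC(=O)CCl)[C@H]2[C@@]1(CCC[C@@]2(C)COC(=O)[C@H]21)COC3=O | intermediate
30 | 16-desmethylene ludongnin A (11-hydroxy-15-oxo-17-nor-6,7-seco-ent-kaurane-6,19:7,20-diolide) | C1C(=O)[C@]23C[C@H]1C[C@@H](O)[C@H]2[C@@]1(CCC[C@@]2(C)COC(=O)[C@H]21)COC3=O | intermediate
31 | ludongnin A, (4R,5R,8S,9S,10R,11R,13S)-11-hydroxy-15-oxo-6,7-seco-ent-kaur-16-ene-6,19:7,20-diolide | C=C1C(=O)[C@]23C[C@H]1C[C@@H](O)[C@H]2[C@@]1(CCC[C@@]2(C)COC(=O)[C@H]21)COC3=O | target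

**Step count and risk**

Total: 20 steps. Longest linear sequence: 17 steps (steps 1–7, then 11–20); steps 8–10 make the butenolide in a side branch.

Steps most likely to fail:

1. Step 18 (C–H insertion). The unstabilised carbenoid may be intercepted by the oxygen of the geminal C7 lactone carbonyl (five-membered carbonyl ylide), may insert into the syn-axial C11–H, or may dimerise if the chair with axial C10 is thinly populated. The fallback sets out from 26 and returns at 29, using a stabilised acceptor/acceptor carbenoid. Acid 26 would be activated with carbonyldiimidazole and C-acylated with magnesium mono-allyl malonate to give the allyl β-keto ester F1. Regitz diazo transfer (p-acetamidobenzenesulfonyl azide, Et3N) would give the allyl α-diazo-β-keto ester F2. Rh(II)-catalysed 1,5-insertion, the best-precedented class for unactivated methylene C–H bonds, would close ring D as the C16 allyl ester F3. Pd(PPh3)4/morpholine deallylation with decarboxylation would then give 29.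

2. Step 11 (cyclisation/Giese cascade). The alkoxycarbonyl radical may add to the butenolide before it cyclises, the hindered tertiary C10 radical may be reduced or disproportionate faster than it adds to the γ-substituted acceptor, or face selectivity at C10 may be poor. The fallback sets out from 9 and returns at 19, separating lactone formation from fragment coupling. Alcohol 9 would be converted with phosgene into the chloroformate F4 and with benzeneselenol/pyridine into the Se-phenyl selenocarbonate F5. Tin hydride-mediated 5-exo cyclisation under air, with oxygen capture of the tertiary radical and PPh3 reduction of the hydroperoxide, would give the C10 tertiary alcohol of the ring A lactone F6 (either C10 epimer serves). Acylation with methyl chlorooxoacetate would give the tertiary methyl oxalate F7 and CsOH the cesium oxalate F8. Photoredox decarboxylative Giese addition of this tertiary oxalate to 18 under the conditions of step 11 would give 19.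

3. Step 14 (lactone transposition). The equilibrium between the bridged 7,11-γ-lactone and the 7,20-δ-lactone may not lie far enough on the δ side, or the C20 alcohol may be diverted into a 6,20-lactone, so that acylation in step 15 captures the wrong hydroxyl. The fallback sets out from 22 and returns at 25, replacing the equilibrium by an irreversible lactonisation. Methanolysis of 22 (K2CO3, MeOH) would open the bridged lactone to the C7 methyl ester C11 alcohol F9. Chloroacetylation would give the C11 chloroacetate F10, and hydrogenolysis the C20 alcohol F11. PPTS-catalysed lactonisation in toluene over molecular sieves, driven by removal of methanol and possible only onto the methyl ester (the tert-butyl ester is inert), would give 25.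

Further compounds
F1 | step 18 | allyl β-keto ester from 26 (C15 ketone, C16 methylene, allyl ester) | C=CCOC(=O)CC(=O)[C@]12CCC[C@@H](OC(=O)CCl)[C@H]1[C@@]1(CCC[C@@]3(C)COC(=O)[C@H]31)COC2=O
F2 | step 18 | allyl α-diazo-β-keto ester | C=CCOC(=O)C(=[N+]=[N-])C(=O)[C@]12CCC[C@@H](OC(=O)CCl)[C@H]1[C@@]1(CCC[C@@]3(C)COC(=O)[C@H]31)COC2=O
F3 | step 18 | allyl 16-carboxylate of 29 (C16 epimers) | C=CCOC(=O)C1C(=O)[C@]23C[C@H]1C[C@@H](OC(=O)CCl)[C@H]2[C@@]1(CCC[C@@]2(C)COC(=O)[C@H]21)COC3=O
F4 | step 11 | [(R)-3-[(benzyloxy)methyl]-1-methylcyclohex-2-en-1-yl]methyl chloroformate | ClC(=O)OC[C@]1(C)CCCC(COCc2ccccc2)=C1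
F5 | step 11 | O-{[(R)-3-[(benzyloxy)methyl]-1-methylcyclohex-2-en-1-yl]methyl} Se-phenyl selenocarbonate | O=C([Se]c1ccccc1)OC[C@]1(C)CCCC(COCc2ccccc2)=C1
F6 | step 11 | (3aR,7aR)-7-[(benzyloxy)methyl]-7-hydroxy-3a-methylhexahydro-2-benzofuran-1(3H)-one (C10 epimers) | OC1(COCc2ccccc2)CCC[C@@]3(C)COC(=O)[C@H]31
F7 | step 11 | methyl oxalate of F6 | COC(=O)C(=O)OC1(COCc2ccccc2)CCC[C@@]3(C)COC(=O)[C@H]31
F8 | step 11 | cesium oxalate of F6 | [Cs+].[O-]C(=O)C(=O)OC1(COCc2ccccc2)CCC[C@@]3(C)COC(=O)[C@H]31
F9 | step 14 | C7 methyl ester, C15 tert-butyl ester, C11 alcohol, C20 benzyl ether | CC(C)(C)OC(=O)[C@]1(C(=O)OC)CCC[C@@H](O)[C@H]1[C@@]1(CCC[C@@]2(C)COC(=O)[C@H]21)COCc1ccccc1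
F10 | step 14 | C11 chloroacetate of F9 | CC(C)(C)OC(=O)[C@]1(C(=O)OC)CCC[C@@H](OC(=O)CCl)[C@H]1[C@@]1(CCC[C@@]2(C)COC(=O)[C@H]21)COCc1ccccc1
F11 | step 14 | C20 alcohol from F10 | CC(C)(C)OC(=O)[C@]1(C(=O)OC)CCC[C@@H](OC(=O)CCl)[C@H]1[C@@]1(CCC[C@@]2(C)COC(=O)[C@H]21)CO
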